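## Retrosynthetic overview

- The plan rests on ring B: a para-phenylene whose only substituents are the ether oxygen to ring A on C1 and the benzylic bridge carbon to ring C on C4. This 1,4 oxygen/carbon pattern is what a 2-oxygenated butadiene and a terminal ynone give after cycloaddition and dehydrogenation.
- Target 22 comes from macrocyclic aryl ketone 21 (C=O to CH2 and O-debenzylation over Pd/C), 21 from cyclohexa-1,4-diene 20 (DDQ), and 20 from open-chain dienyl ether/ynone 19 by a macrocyclising intramolecular Diels–Alder reaction.
- 19 comes from bibenzyl phenol 12: acrylate and Tebbe methylenation build the 2-aryloxybutadiene on the ring A oxygen, then the CH2CH2OTBS arm on ring C is turned into CH2C(=O)C≡CH.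
- 12 comes from a Wittig/diimide union (the A–D bridge) of aldehyde 7 with phosphonium salt 9; 7 comes from an Ullmann ether coupling (the C–O–D link) of phenol 5 with 3-bromobenzaldehyde.
- Rings A, C and D are bought as arenes; ring B and the 19-membered macrocycle form last, in one event, and ring B is then aromatised.

Key step: step 14

Remark on the chemistry: isovanillyl alcohol (one reduction away from isovanillin) is taken as the commercial ring A source. Stilbene 11 is carried as an E/Z mixture and alcohol 18 as the racemate, because both elements disappear in steps 7 and 13. The target has no stereocentre.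

## Route

Step 1
Reactants: 1 4-(benzyloxy)-3-hydroxybenzaldehyde
Product: 2 2-(benzyloxy)-5-vinylphenol
Conditions: Ph3PCH3Br (2.5 equiv), KOtBu (2.5 equiv), THF, 0 °C → rt
Reagents that add atoms: methyltriphenylphosphonium bromide, C[P+](c1ccccc1)(c1ccccc1)c1ccccc1.[Br-]
Why: Wittig methylenation in which excess ylide first deprotonates the phenol, and the resulting meta-phenoxide cannot deactivate the aldehyde by resonance, so the non-stabilised ylide should still add cleanly.

Step 2
Reactants: 2 2-(benzyloxy)-5-vinylphenol
Product: 4 2-(benzyloxy)-5-(2-hydroxyethyl)phenol, via B-(2-arylethyl)-9-borabicyclononane 3 (not isolated)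
Conditions: 9-BBN (2.5 equiv), THF, 0 °C → rt; then aq. NaOH, H2O2, 0 °C → rt
Reagents that add atoms: 9-BBN, B1C2CCCC1CCC2 (boron held only in 3); hydrogen peroxide, OO
Why: Hydroboration–oxidation, in which the bulky borane places boron on the terminal carbon of the styrene and alkaline peroxide then gives the primary alcohol, the extra borane covering the phenolic OH.

Step 3
Reactants: 4 2-(benzyloxy)-5-(2-hydroxyethyl)phenol
Product: 5 2-(benzyloxy)-5-[2-(tert-butyldimethylsilyloxy)ethyl]phenol
Conditions: TBSCl (1.05 equiv), imidazole, CH2Cl2, −20 → 0 °C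
Reagents that add atoms: tert-butyldimethylsilyl chloride, CC(C)(C)[Si](C)(C)Cl
Why: Corey silylation with one equivalent of chlorosilane, which should take the unhindered primary alcohol in preference to the phenol flanked by the benzyloxy group, as in the selective silylation of tyrosol-type diols.

Step 4
Reactants: 5 2-(benzyloxy)-5-[2-(tert-butyldimethylsilyloxy)ethyl]phenol; 6 3-bromobenzaldehyde
Product: 7 3-{2-(benzyloxy)-5-[2-(tert-butyldimethylsilyloxy)ethyl]phenoxy}benzaldehyde
Conditions: CuI (10 mol %), N,N-dimethylglycine hydrochloride (30 mol %), Cs2CO3, 1,4-dioxane, 90 °C, argon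
Reagents that add atoms: none
Why: Ligand-accelerated Ullmann diaryl ether synthesis, in which the formyl-activated aryl bromide couples with the phenoxide at a temperature that spares the aldehyde, the benzyl ether and the silyl ether, and the tertiary amino acid ligand cannot condense with the aldehyde.

Step 5
Reactants: 8 3-hydroxy-4-methoxybenzyl alcohol (isovanillyl alcohol)
Product: 9 (3-hydroxy-4-methoxybenzyl)triphenylphosphonium bromide
Conditions: PPh3·HBr, MeCN, reflux
Reagents that add atoms: triphenylphosphine hydrobromide, [Br-].c1ccc(cc1)[PH+](c1ccccc1)c1ccccc1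
Why: Acid-mediated substitution of a benzylic alcohol activated by the para-methoxy group, which gives the phosphonium salt directly and leaves the phenol free.

Step 6
Reactants: 7 3-{2-(benzyloxy)-5-[2-(tert-butyldimethylsilyloxy)ethyl]phenoxy}benzaldehyde; 9 (3-hydroxy-4-methoxybenzyl)triphenylphosphonium bromide
Product: 11 5-[2-(3-{2-(benzyloxy)-5-[2-(tert-butyldimethylsilyloxy)ethyl]phenoxy}phenyl)ethenyl]-2-methoxyphenol (E/Z mixture), via phenoxide ylide 10 (not isolated)
Conditions: 9 (1.2 equiv), KOtBu (2.5 equiv), THF, 0 °C; then 7, 0 °C → rt; aq. NH4Cl work-up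
Reagents that add atoms: none
Why: Wittig olefination with a semi-stabilised benzylic ylide whose meta-oxido group cannot form a quinone methide, so two equivalents of base should give a reactive phenoxide ylide that condenses with the non-enolisable aldehyde.

Step 7
Reactants: 11 stilbene phenol (E/Z mixture)
Product: 12 5-[2-(3-{2-(benzyloxy)-5-[2-(tert-butyldimethylsilyloxy)ethyl]phenoxy}phenyl)ethyl]-2-methoxyphenol
Conditions: TsNHNH2 (excess, portionwise), NaOAc, THF/H2O, reflux
Reagents that add atoms: none
Why: Diimide reduction, in which diimide from the thermal fragmentation of tosylhydrazide transfers hydrogen in a concerted way to the stilbene C=C only, so the benzyl ether, the buffered silyl ether and the arenes are left alone and both alkene isomers converge.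

Step 8
Reactants: 12 bibenzyl phenol; 13 acryloyl chloride
Product: 14 aryl acrylate, 5-[2-(3-{2-(benzyloxy)-5-[2-(tert-butyldimethylsilyloxy)ethyl]phenoxy}phenyl)ethyl]-2-methoxyphenyl prop-2-enoate
Conditions: Et3N, CH2Cl2, BHT (trace), −20 → 0 °C
Reagents that add atoms: none
Why: O-acylation of the only free hydroxyl by the acid chloride, which at low temperature is much faster than conjugate addition to the acrylate.

Step 9
Reactants: 14 aryl acrylate
Product: 15 2-aryloxybuta-1,3-diene, tert-butyl{2-[4-(benzyloxy)-3-(3-{2-[3-(buta-1,3-dien-2-yloxy)-4-methoxyphenyl]ethyl}phenoxy)phenyl]ethoxy}dimethylsilane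
Conditions: Cp2Ti(μ-Cl)(μ-CH2)AlMe2 (Tebbe reagent, 1.3 equiv), pyridine (cat.), THF/toluene, −40 °C → rt; aq. NaOH quench; basic alumina
Reagents that add atoms: Tebbe reagent, C[Al-]1(C)C[Ti](C2C=CC=C2)(C2C=CC=C2)[Cl+]1
Why: Tebbe methylenation, in which the titanium methylidene adds [2+2] to the ester carbonyl and cycloreversion driven by the Ti=O bond gives the enol ether, a reaction established for aryl esters and for α,β-unsaturated esters and inert towards silyl, benzyl and diaryl ethers.

Step 10
Reactants: 15 2-aryloxybuta-1,3-diene silyl ether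
Product: 16 2-[4-(benzyloxy)-3-(3-{2-[3-(buta-1,3-dien-2-yloxy)-4-methoxyphenyl]ethyl}phenoxy)phenyl]ethanol
Conditions: Bu4NF, THF, 0 °C → rt
Reagents that add atoms: none
Why: Fluoride-mediated desilylation driven by the Si–F bond, run under basic conditions that the acid-labile aryl dienyl ether should tolerate.

Step 11
Reactants: 16 dienyl ether alcohol
Product: 17 2-[4-(benzyloxy)-3-(3-{2-[3-(buta-1,3-dien-2-yloxy)-4-methoxyphenyl]ethyl}phenoxy)phenyl]acetaldehyde
Conditions: Dess–Martin periodinane, NaHCO3, CH2Cl2, 0 °C → rt; used at once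
Reagents that add atoms: none
Why: Dess–Martin oxidation, which is buffered, stops at the aldehyde and does not attack the enol ether diene.

Step 12
Reactants: 17 dienyl ether arylacetaldehyde
Product: 18 1-[4-(benzyloxy)-3-(3-{2-[3-(buta-1,3-dien-2-yloxy)-4-methoxyphenyl]ethyl}phenoxy)phenyl]but-3-yn-2-ol (racemic)
Conditions: HC≡CMgBr (2 equiv), THF, −78 → −20 °C; aq. NH4Cl
Reagents that add atoms: ethynylmagnesium bromide, C#C[Mg]Br
Why: 1,2-Addition of an alkynyl Grignard reagent to the aldehyde, which at low temperature should outpace enolisation; the new carbinol centre forms as the racemate and is removed in step 13.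

Step 13
Reactants: 18 dienyl ether propargylic alcohol
Product: 19 1-[4-(benzyloxy)-3-(3-{2-[3-(buta-1,3-dien-2-yloxy)-4-methoxyphenyl]ethyl}phenoxy)phenyl]but-3-yn-2-one (open-chain dienyl ether/ynone)
Conditions: Dess–Martin periodinane, NaHCO3, CH2Cl2, 0 °C
Reagents that add atoms: none
Why: Dess–Martin oxidation of a secondary propargylic alcohol to the terminal ynone under buffered, non-nucleophilic conditions, which also removes the stereocentre.

Step 14
Reactants: 19 open-chain dienyl ether/ynone
Product: 20 macrocyclic 1-aryloxy-4-acylcyclohexa-1,4-diene (ring B as the diene inside the 19-membered ring, ring C oxygen benzylated)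
Conditions: toluene (1 mM final, syringe-pump addition), BHT (cat.), 110 °C, argon; concentrated and used crude
Reagents that add atoms: none
Why: Proposed new method: the CH2 terminus next to the aryloxy-bearing diene carbon is the nucleophilic end and the terminal CH of the ynone the electrophilic end, so an asynchronous concerted [4+2] cycloaddition through the s-cis diene should join these two carbons and join the other diene terminus to the acyl-bearing alkyne carbon, giving the 1-aryloxy-4-acylcyclohexa-1,4-diene. The closest known reaction types are the para-selective intermolecular Diels–Alder reactions of 2-oxygenated butadienes with ynones and the macrocyclising, arene-forming intramolecular Diels–Alder reactions of tethered dienes and alkynes used for cyclophanes. The six-membered ring B closes by the cycloaddition itself, and the 19-membered macrocycle closes in the same event, because the 15-atom tether links the diene oxygen to the ynone carbonyl across the 1,4-positions of the new ring. No stereocentre is formed. The step needs para over meta regiochemistry, which the donor oxygen on the diene and the acceptor carbonyl on the alkyne should secure because the long unstrained tether cannot override them, and ring closure over oligomerisation, which high dilution with slow addition should secure.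

Step 15
Reactants: 20 macrocyclic cyclohexa-1,4-diene
Product: 21 macrocyclic aryl ketone with ring B aromatic (ring B–C(=O)–CH2–ring C, ring C oxygen benzylated)
Conditions: DDQ (1.1 equiv), toluene, rt
Reagents that add atoms: none
Why: DDQ dehydrogenation of a cyclohexa-1,4-diene (hydride abstraction then proton loss), driven by aromatisation and fast enough at room temperature that the benzyl ether and the benzylic positions should not be touched.

Step 16
Reactants: 21 macrocyclic aryl ketone
Product: 22 target macrocycle CNP0132125.0
Conditions: H2 (4 atm), 10% Pd/C, AcOH/EtOAc, HClO4 (cat.), rt → 40 °C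
Reagents that add atoms: none
Why: Catalytic hydrogenation of the aryl ketone to the benzylic alcohol, acid-promoted hydrogenolysis of its C–O bond (helped by the para-aryloxy donor) to the methylene, and hydrogenolysis of the benzyl ether in the same operation.

## Compound list

1 | 4-(benzyloxy)-3-hydroxybenzaldehyde | O=Cc1ccc(OCc2ccccc2)c(O)c1 | starting material
2 | 2-(benzyloxy)-5-vinylphenol | C=Cc1ccc(OCc2ccccc2)c(O)c1 | intermediate
3 | B-[2-(4-benzyloxy-3-hydroxyphenyl)ethyl]-9-borabicyclo[3.3.1]nonane (not isolated) | Oc1cc(CCB2C3CCCC2CCC3)ccc1OCc1ccccc1 | intermediate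
4 | 2-(benzyloxy)-5-(2-hydroxyethyl)phenol | OCCc1ccc(OCc2ccccc2)c(O)c1 | intermediate
5 | 2-(benzyloxy)-5-[2-(tert-butyldimethylsilyloxy)ethyl]phenol | CC(C)(C)[Si](C)(C)OCCc1ccc(OCc2ccccc2)c(O)c1 | intermediate
6 | 3-bromobenzaldehyde | O=Cc1cccc(Br)c1 | starting material
7 | 3-{2-(benzyloxy)-5-[2-(tert-butyldimethylsilyloxy)ethyl]phenoxy}benzaldehyde | CC(C)(C)[Si](C)(C)OCCc1ccc(OCc2ccccc2)c(Oc2cccc(C=O)c2)c1 | intermediate
8 | 3-hydroxy-4-methoxybenzyl alcohol (isovanillyl alcohol) | COc1ccc(CO)cc1O | starting material
9 | (3-hydroxy-4-methoxybenzyl)triphenylphosphonium bromide | COc1ccc(C[P+](c2ccccc2)(c2ccccc2)c2ccccc2)cc1O.[Br-] | intermediate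
10 | potassium 2-methoxy-5-[(triphenylphosphoranylidene)methyl]phenolate (not isolated) | COc1ccc(C=P(c2ccccc2)(c2ccccc2)c2ccccc2)cc1[O-].[K+] | intermediate
11 | 5-[2-(3-{2-(benzyloxy)-5-[2-(tert-butyldimethylsilyloxy)ethyl]phenoxy}phenyl)ethenyl]-2-methoxyphenol (E/Z mixture, geometry left open) | COc1ccc(C=Cc2cccc(Oc3cc(CCO[Si](C)(C)C(C)(C)C)ccc3OCc3ccccc3)c2)cc1O | intermediate
12 | 5-[2-(3-{2-(benzyloxy)-5-[2-(tert-butyldimethylsilyloxy)ethyl]phenoxy}phenyl)ethyl]-2-methoxyphenol | COc1ccc(CCc2cccc(Oc3cc(CCO[Si](C)(C)C(C)(C)C)ccc3OCc3ccccc3)c2)cc1O | intermediate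
13 | acryloyl chloride | C=CC(=O)Cl | starting material
14 | aryl acrylate of 12 | COc1ccc(CCc2cccc(Oc3cc(CCO[Si](C)(C)C(C)(C)C)ccc3OCc3ccccc3)c2)cc1OC(=O)C=C | intermediate
15 | 2-aryloxybuta-1,3-diene silyl ether | COc1ccc(CCc2cccc(Oc3cc(CCO[Si](C)(C)C(C)(C)C)ccc3OCc3ccccc3)c2)cc1OC(=C)C=C | intermediate
16 | dienyl ether primary alcohol | COc1ccc(CCc2cccc(Oc3cc(CCO)ccc3OCc3ccccc3)c2)cc1OC(=C)C=C | intermediate
17 | dienyl ether arylacetaldehyde | COc1ccc(CCc2cccc(Oc3cc(CC=O)ccc3OCc3ccccc3)c2)cc1OC(=C)C=C | intermediate
18 | dienyl ether propargylic alcohol (racemic) | COc1ccc(CCc2cccc(Oc3cc(CC(O)C#C)ccc3OCc3ccccc3)c2)cc1OC(=C)C=C | intermediate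
19 | open-chain 2-aryloxybuta-1,3-diene/terminal ynone | COc1ccc(CCc2cccc(Oc3cc(CC(=O)C#C)ccc3OCc3ccccc3)c2)cc1OC(=C)C=C | intermediate
20 | macrocyclic 1-aryloxy-4-acylcyclohexa-1,4-diene | COc1ccc2cc1OC1=CCC(=CC1)C(=O)Cc1ccc(OCc3ccccc3)c(c1)Oc1cccc(c1)CC2 | intermediate
21 | macrocyclic aryl ketone, ring B aromatic | COc1ccc2cc1Oc1ccc(cc1)C(=O)Cc1ccc(OCc3ccccc3)c(c1)Oc1cccc(c1)CC2 | intermediate
22 | CNP0132125.0 | COc1ccc2cc1Oc1ccc(cc1)CCc1ccc(O)c(c1)Oc1cccc(c1)CC2 | target

## Step count and risks

Total step count: 16 (steps 1–16, step 5 being the one-step side branch to 9).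
Longest linear sequence: 15 steps (1 → 22 through steps 1–4 and 6–16).

Steps most likely to fail:

1. Step 14 (proposed new method). Intermolecular cycloaddition could lead to oligomers in place of ring closure, the electronic preference could erode so that the meta adduct forms, or the terminal ynone or the dienyl ether could decompose thermally before cyclisation; a mild Lewis acid (Me2AlCl or ZnCl2 in CH2Cl2 at low temperature) would be tried first within the step. Fallback by known chemistry, setting out from phenol 12 and coming back to the route at 22: the ring A phenol is O-arylated with excess 1,4-diiodobenzene (CuI, N,N-dimethylglycine hydrochloride, Cs2CO3, dioxane, 90 °C) to give the 4-iodophenyl ether F1. Desilylation with Bu4NF gives the primary alcohol F2, and buffered Dess–Martin oxidation gives the iodoaryl arylacetaldehyde F3. An intramolecular Nozaki–Hiyama–Kishi reaction (CrCl2 in excess, NiCl2 catalytic, DMF, high dilution) then adds the aryl iodide carbon of ring B to the aldehyde and closes the 19-membered ring as the macrocyclic benzylic carbinol F4 (racemic). Under the conditions of step 16, F4 should lose both the benzylic hydroxyl and the benzyl ether and give 22.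

2. Step 9. The acrylate or the product diene could polymerise, methylenation could stay incomplete, or the dienyl ether could hydrolyse during quench and chromatography. Fallback, setting out from phenol 12 and coming back at 15: palladium-catalysed opening of 2-vinyloxirane by the phenol (Pd2(dba)3·CHCl3, racemic trans-N,N'-(cyclohexane-1,2-diyl)bis[2-(diphenylphosphino)benzamide], CH2Cl2, rt) should give the branched 2-aryloxybut-3-en-1-ol F5. Iodination (I2, PPh3, imidazole) gives the primary iodide F6, and E2 elimination with KOtBu in THF at 0 °C removes the allylic, oxygen-bearing hydrogen to form the 2-aryloxybuta-1,3-diene 15. This is the classical dehydrohalogenation route to aryl vinyl ethers, and it avoids titanium reagents and ester intermediates.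

3. Step 12. The arylacetaldehyde could enolise and self-condense under the basic Grignard conditions, and the acid-labile dienyl ether could erode over the three consecutive steps 11–13. Fallback, setting out from aldehyde 17 and coming back at 19 (step 13 is then not needed): Pinnick oxidation (NaClO2, NaH2PO4, 2-methyl-2-butene in large excess, t-BuOH/H2O, 0 °C) gives the arylacetic acid F7. Coupling with N,O-dimethylhydroxylamine hydrochloride (EDC·HCl, i-Pr2NEt, CH2Cl2) gives the Weinreb amide F8. Acyl substitution with HC≡CMgBr (THF, −20 → 0 °C, inverse quench into cold aqueous NH4Cl) should deliver ynone 19 directly through the stable chelated tetrahedral intermediate.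

## Further compounds

F1 | step 14 | 4-iodophenyl ether of phenol 12 | COc1ccc(CCc2cccc(Oc3cc(CCO[Si](C)(C)C(C)(C)C)ccc3OCc3ccccc3)c2)cc1Oc1ccc(I)cc1
F2 | step 14 | iodoaryl ether primary alcohol | COc1ccc(CCc2cccc(Oc3cc(CCO)ccc3OCc3ccccc3)c2)cc1Oc1ccc(I)cc1
F3 | step 14 | iodoaryl ether arylacetaldehyde | COc1ccc(CCc2cccc(Oc3cc(CC=O)ccc3OCc3ccccc3)c2)cc1Oc1ccc(I)cc1
F4 | step 14 | macrocyclic benzylic carbinol (racemic) | COc1ccc2cc1Oc1ccc(cc1)C(O)Cc1ccc(OCc3ccccc3)c(c1)Oc1cccc(c1)CC2
F5 | step 9 | 2-aryloxybut-3-en-1-ol from 12 (racemic) | COc1ccc(CCc2cccc(Oc3cc(CCO[Si](C)(C)C(C)(C)C)ccc3OCc3ccccc3)c2)cc1OC(CO)C=C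
F6 | step 9 | 1-iodo-2-aryloxybut-3-ene (racemic) | COc1ccc(CCc2cccc(Oc3cc(CCO[Si](C)(C)C(C)(C)C)ccc3OCc3ccccc3)c2)cc1OC(CI)C=C
F7 | step 12 | dienyl ether arylacetic acid | COc1ccc(CCc2cccc(Oc3cc(CC(O)=O)ccc3OCc3ccccc3)c2)cc1OC(=C)C=C
F8 | step 12 | dienyl ether Weinreb amide | COc1ccc(CCc2cccc(Oc3cc(CC(=O)N(C)OC)ccc3OCc3ccccc3)c2)cc1OC(=C)C=C
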